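The cyclobutane is cut at C1–C8, the bond from the quaternary O/phenethyl carbon C1 of lactone ring A to C8, whose pyranone carbon C6′ is a carboxyl equivalent. This maps onto a cis-fused ring-A cyclopentanone in which that carboxyl carbon is the ketone and C8 the adjacent diazo carbon. One photochemical Wolff shift then makes the C1–C8 bond, contracts five to four and releases the C8 acid for pyranone construction. The diazo ketone precursor already holds ring A, the C1 quaternary centre and phenyl syn to ring A. It is assembled by an amine/carbene annulation, an acylketene lactonisation and a dehydrogenation–hydrogenation reset of the benzylic centre.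

Key step: step 9

Numbering: C1–C8 follow the 2-oxabicyclo[4.2.0]octene numbering of the target; C4a–C7a follow the cyclopenta[b]pyran numbering of the bicyclic ketones (C7a becomes C1, C4a becomes C6, C5 becomes C7, C6 becomes C8).

Assumption: in step 2 the carbinol is taken to form cis to the ester and trans to phenyl (the 2-phenylethyl group turning away from the ester); carbinol epimers are removed by chromatography before the benzylic centre is erased in step 6.

Step 1
Reactants: 1 tert-butyl acetoacetate; 2 benzyl bromide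
Product: 4 tert-butyl 3-oxo-5-phenylpentanoate, via acetoacetate dianion 3 (not isolated)
Conditions: NaH, THF, 0 °C; n-BuLi, 0 °C; then 2, 0 °C to rt; 1 M HCl
Reagents that add atoms: none
Why: γ-Alkylation of a β-keto ester dianion, in which the benzylic bromide reacts only at the more basic terminal carbon, installs the 2-phenylethyl chain without forming a stereocenter.

Step 2
Reactants: 4 tert-butyl 3-oxo-5-phenylpentanoate; 5 (E)-cinnamaldehyde
Product: 7 tert-butyl (1R,2R,5S)-2-hydroxy-3-oxo-5-phenyl-2-(2-phenylethyl)cyclopentane-1-carboxylate, via Michael adduct aldehyde 6 (not isolated)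
Conditions: (R)-α,α-diphenylprolinol trimethylsilyl ether (20 mol%), 2-(pentafluorophenyl)-6,7-dihydro-5H-pyrrolo[2,1-c][1,2,4]triazolium tetrafluoroborate (10 mol%), NaOAc (10 mol%), CHCl3, rt
Reagents that add atoms: none
Why: Relay of iminium-ion Michael addition and carbene-catalysed intramolecular crossed benzoin reaction, a known pairing for β-keto esters and enals: the (R)-prolinol ether blocks one face of the iminium ion so that the benzylic carbon forms S, the acidic carbon between the carbonyls settles trans to phenyl, and the acyl anion equivalent closes onto the ketone with the 2-phenylethyl group turned away from the ester, which should place the tertiary hydroxyl cis to the ester and trans to phenyl and so fix C2 (later C7a, then C1).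

Step 3
Reactants: 7 tert-butyl (1R,2R,5S)-2-hydroxy-3-oxo-5-phenyl-2-(2-phenylethyl)cyclopentane-1-carboxylate
Product: 8 (1R,2R,5S)-2-hydroxy-3-oxo-5-phenyl-2-(2-phenylethyl)cyclopentane-1-carboxylic acid
Conditions: TFA, CH2Cl2, 0 °C to rt
Reagents that add atoms: none
Why: Acidolysis of the tert-butyl ester with loss of 2-methylpropene frees the acid without base, so the β-hydroxy ketone cannot undergo retro-aldol cleavage and no stereocenter is touched.

Step 4
Reactants: 8 (1R,2R,5S)-2-hydroxy-3-oxo-5-phenyl-2-(2-phenylethyl)cyclopentane-1-carboxylic acid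
Product: 10 (4aS,5S,7aR)-4-hydroxy-5-phenyl-7a-(2-phenylethyl)-4a,5,6,7a-tetrahydrocyclopenta[b]pyran-2,7-dione, via acyl Meldrum's acid 9 (not isolated)
Conditions: Meldrum's acid, DCC, DMAP, CH2Cl2, 0 °C to rt; then toluene, 90 °C
Reagents that add atoms: Meldrum's acid (2,2-dimethyl-1,3-dioxane-4,6-dione), CC1(C)OC(=O)CC(=O)O1
Why: C-Acylation of Meldrum's acid followed by thermolysis to an acylketene, which is captured by the neighbouring tertiary hydroxyl, builds ring A as its β-keto lactone under neutral conditions; only the cis hydroxy acid can close, so the ring fusion is cis and C4a and C7a keep their configurations.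

Step 5
Reactants: 10 (4aS,5S,7aR)-4-hydroxy-5-phenyl-7a-(2-phenylethyl)-4a,5,6,7a-tetrahydrocyclopenta[b]pyran-2,7-dione
Product: 11 (4aS,5S,7aR)-4-methoxy-5-phenyl-7a-(2-phenylethyl)-4a,5,6,7a-tetrahydrocyclopenta[b]pyran-2,7-dione
Conditions: Me2SO4, K2CO3, acetone, rt to 40 °C
Reagents that add atoms: dimethyl sulfate, COS(=O)(=O)OC
Why: O-Methylation of the enolised β-keto lactone (a vinylogous acid) gives the 4-methoxy-5,6-dihydro-2-pyranone of ring A, and the carbonate base is too weak to enolise the ketone or open the lactone, so no stereocenter changes.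

Step 6
Reactants: 11 (4aS,5S,7aR)-4-methoxy-5-phenyl-7a-(2-phenylethyl)-4a,5,6,7a-tetrahydrocyclopenta[b]pyran-2,7-dione
Product: 13 (4aS,7aR)-4-methoxy-5-phenyl-7a-(2-phenylethyl)-4a,7a-dihydrocyclopenta[b]pyran-2,7-dione, via trimethylsilyl enol ether 12 (not isolated)
Conditions: TMSOTf, Et3N, CH2Cl2, 0 °C; then Pd(OAc)2, MeCN, rt
Reagents that add atoms: none
Why: Saegusa–Ito oxidation, in which soft enolisation can only go toward C6 because C7a is quaternary and palladium diacetate turns the silyl enol ether into the C5=C6 enone, deliberately erases the benzylic stereocenter once it has relayed its chirality to C7a.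

Step 7
Reactants: 13 (4aS,7aR)-4-methoxy-5-phenyl-7a-(2-phenylethyl)-4a,7a-dihydrocyclopenta[b]pyran-2,7-dione
Product: 14 (4aS,5R,7aR)-4-methoxy-5-phenyl-7a-(2-phenylethyl)-4a,5,6,7a-tetrahydrocyclopenta[b]pyran-2,7-dione
Conditions: H2 (1 atm), 5% Pd/C, EtOAc, rt
Reagents that add atoms: none
Why: Heterogeneous hydrogenation of the 3-phenylcyclopentenone should deliver hydrogen to the convex face of the cis-fused bicycle, the face of H-4a and anti to the ring A carbon on C4a, which leaves phenyl cis to ring A (5R); the vinylogous carbonate double bond of ring A is inert here.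

Step 8
Reactants: 14 (4aS,5R,7aR)-4-methoxy-5-phenyl-7a-(2-phenylethyl)-4a,5,6,7a-tetrahydrocyclopenta[b]pyran-2,7-dione
Product: 16 (4aS,5R,7aR)-6-diazo-4-methoxy-5-phenyl-7a-(2-phenylethyl)-4a,5-dihydrocyclopenta[b]pyran-2,7(6H,7aH)-dione, via 6-trifluoroacetyl ketone 15 (not isolated)
Conditions: LiHMDS, THF, −78 °C; CF3CO2CH2CF3; 1 M HCl; then MsN3, Et3N, H2O, MeCN, rt
Reagents that add atoms: methanesulfonyl azide, CS(=O)(=O)N=[N+]=[N-]
Why: Deacylative Regitz diazo transfer, with kinetic deprotonation at C6 (the only α-methylene), trifluoroacetyl activation and transfer from the sulfonyl azide with loss of the activating group, installs the diazo group without touching a stereocenter.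

Step 9
Reactants: 16 (4aS,5R,7aR)-6-diazo-4-methoxy-5-phenyl-7a-(2-phenylethyl)-4a,5-dihydrocyclopenta[b]pyran-2,7(6H,7aH)-dione
Product: 18 (1R,6S,7S)-5-methoxy-3-oxo-7-phenyl-1-(2-phenylethyl)-2-oxabicyclo[4.2.0]oct-4-ene-8-carboxylic acid (C8 epimer mixture), via ketene 17 (not isolated)
Conditions: hν (365 nm LED, Pyrex), THF/H2O 4:1, argon, 10 °C
Reagents that add atoms: water, O
Why: Excitation of the s-cis-locked cyclic diazo ketone expels N2 with concerted 1,2-shift of C7a (future C1) from the carbonyl carbon to the diazo carbon (future C8), a photochemical Wolff rearrangement whose closest precedent is the contraction of 2-diazocyclopentanones to cyclobutanecarboxylic acid derivatives. The cyclobutane is closed not by an end-to-end cyclisation but by this 1,2-shift, which contracts the five-membered ring by pushing the former carbonyl carbon out as the exocyclic ketene carbon, and water then adds to the ketene. C1 migrates suprafacially with retention, so the O/2-phenylethyl quaternary centre and the cis ring A fusion are carried over unchanged. The new C8 centre arises when the acid enol is protonated under substrate control from the less hindered convex face, which should favour the epimer with CO2H cis to phenyl; this is tolerated because C8 is equilibrated in step 11. The selectivity needed is Wolff shift over 1,2-hydride shift from the benzylic C5–H and over O–H insertion, and it is secured by the enforced s-cis geometry, by direct unsensitised irradiation above 300 nm and by C7a being the only group able to migrate.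

Step 10
Reactants: 18 (1R,6S,7S)-5-methoxy-3-oxo-7-phenyl-1-(2-phenylethyl)-2-oxabicyclo[4.2.0]oct-4-ene-8-carboxylic acid (C8 epimer mixture); 19 methyl acetoacetate
Product: 22 methyl 5-[(1R,6S,7S)-5-methoxy-3-oxo-7-phenyl-1-(2-phenylethyl)-2-oxabicyclo[4.2.0]oct-4-en-8-yl]-3,5-dioxopentanoate (C8 epimer mixture), via acyl imidazolide 20 (not isolated), via methyl acetoacetate dianion 21 (not isolated)
Conditions: 18, CDI, THF, rt; added at −78 °C to the dianion from 19 (NaH, then n-BuLi, THF, 0 °C); to 0 °C; 1 M HCl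
Reagents that add atoms: none
Why: Claisen-type C-acylation of the acetoacetate dianion at its terminal carbon by the N-acylimidazole, which is far more electrophilic than the vinylogous carbonate of ring A, gives the 3,5-dioxo ester; C8 is not controlled here.

Step 11
Reactants: 22 methyl 5-[(1R,6S,7S)-5-methoxy-3-oxo-7-phenyl-1-(2-phenylethyl)-2-oxabicyclo[4.2.0]oct-4-en-8-yl]-3,5-dioxopentanoate (C8 epimer mixture)
Product: 23 (1R,6S,7S,8S)-8-(4-hydroxy-2-oxo-2H-pyran-6-yl)-5-methoxy-7-phenyl-1-(2-phenylethyl)-2-oxabicyclo[4.2.0]oct-4-en-3-one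
Conditions: DBU, toluene, rt to 60 °C; then 1 M HCl
Reagents that add atoms: none
Why: Base-mediated lactonisation of the 3,5-dioxo ester (enol oxygen onto the ester, loss of methanol) gives the 4-hydroxy-2-pyranone, while C8, now α to a ketone, should equilibrate by reversible enolisation toward the epimer with the side chain trans to phenyl before the ring closes; residual epimer is removed by chromatography.

Step 12
Reactants: 23 (1R,6S,7S,8S)-8-(4-hydroxy-2-oxo-2H-pyran-6-yl)-5-methoxy-7-phenyl-1-(2-phenylethyl)-2-oxabicyclo[4.2.0]oct-4-en-3-one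
Product: 24 (1R,6S,7S,8S)-5-methoxy-8-(4-methoxy-2-oxo-2H-pyran-6-yl)-7-phenyl-1-(2-phenylethyl)-2-oxabicyclo[4.2.0]oct-4-en-3-one
Conditions: Me2SO4, K2CO3, acetone, 40 °C
Reagents that add atoms: dimethyl sulfate, COS(=O)(=O)OC
Why: O-Methylation of the 4-hydroxy-2-pyranone at O4, the usual regiochemistry for 6-alkyl-4-hydroxy-2-pyranones under these conditions, completes the second methoxypyranone without touching a stereocenter.

Compound list
1 | tert-butyl acetoacetate | CC(=O)CC(=O)OC(C)(C)C | starting material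
2 | benzyl bromide | BrCc1ccccc1 | starting material
3 | sodium lithium dianion of tert-butyl acetoacetate | [Na+].[Li+].[CH2-]C(=O)[CH-]C(=O)OC(C)(C)C | intermediate
4 | tert-butyl 3-oxo-5-phenylpentanoate | CC(C)(C)OC(=O)CC(=O)CCc1ccccc1 | intermediate
5 | (E)-cinnamaldehyde | O=C/C=C/c1ccccc1 | starting material
6 | tert-butyl 3-oxo-2-[(1S)-3-oxo-1-phenylpropyl]-5-phenylpentanoate (C2 epimers) | CC(C)(C)OC(=O)C(C(=O)CCc1ccccc1)[C@H](CC=O)c1ccccc1 | intermediate
7 | tert-butyl (1R,2R,5S)-2-hydroxy-3-oxo-5-phenyl-2-(2-phenylethyl)cyclopentane-1-carboxylate (OH cis to ester, phenyl trans to both) | O[C@]1(CCc2ccccc2)[C@H](C(=O)OC(C)(C)C)[C@@H](c2ccccc2)CC1=O | intermediate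
8 | (1R,2R,5S)-2-hydroxy-3-oxo-5-phenyl-2-(2-phenylethyl)cyclopentane-1-carboxylic acid | O[C@]1(CCc2ccccc2)[C@H](C(=O)O)[C@@H](c2ccccc2)CC1=O | intermediate
9 | 5-{[(1R,2R,5S)-2-hydroxy-3-oxo-5-phenyl-2-(2-phenylethyl)cyclopentyl]carbonyl}-2,2-dimethyl-1,3-dioxane-4,6-dione | O[C@]1(CCc2ccccc2)[C@H](C(=O)C2C(=O)OC(C)(C)OC2=O)[C@@H](c2ccccc2)CC1=O | intermediate
10 | (4aS,5S,7aR)-4-hydroxy-5-phenyl-7a-(2-phenylethyl)-4a,5,6,7a-tetrahydrocyclopenta[b]pyran-2,7-dione (cis-fused, phenyl trans to ring A) | OC1=CC(=O)O[C@]2(CCc3ccccc3)[C@H]1[C@@H](c1ccccc1)CC2=O | intermediate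
11 | (4aS,5S,7aR)-4-methoxy-5-phenyl-7a-(2-phenylethyl)-4a,5,6,7a-tetrahydrocyclopenta[b]pyran-2,7-dione | COC1=CC(=O)O[C@]2(CCc3ccccc3)[C@H]1[C@@H](c1ccccc1)CC2=O | intermediate
12 | 7-trimethylsilyl enol ether of 11 (C6=C7 enol ether, other centres as in 11) | COC1=CC(=O)O[C@]2(CCc3ccccc3)[C@H]1[C@@H](c1ccccc1)C=C2O[Si](C)(C)C | intermediate
13 | (4aS,7aR)-4-methoxy-5-phenyl-7a-(2-phenylethyl)-4a,7a-dihydrocyclopenta[b]pyran-2,7-dione | COC1=CC(=O)O[C@]2(CCc3ccccc3)[C@H]1C(c1ccccc1)=CC2=O | intermediate
14 | (4aS,5R,7aR)-4-methoxy-5-phenyl-7a-(2-phenylethyl)-4a,5,6,7a-tetrahydrocyclopenta[b]pyran-2,7-dione (cis-fused, phenyl cis to ring A) | COC1=CC(=O)O[C@]2(CCc3ccccc3)[C@H]1[C@H](c1ccccc1)CC2=O | intermediate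
15 | 6-(trifluoroacetyl) derivative of 14 (C6 undefined, enolised; other centres as in 14) | COC1=CC(=O)O[C@]2(CCc3ccccc3)[C@H]1[C@H](c1ccccc1)C(C(=O)C(F)(F)F)C2=O | intermediate
16 | (4aS,5R,7aR)-6-diazo-4-methoxy-5-phenyl-7a-(2-phenylethyl)-4a,5-dihydrocyclopenta[b]pyran-2,7(6H,7aH)-dione | COC1=CC(=O)O[C@]2(CCc3ccccc3)[C@H]1[C@H](c1ccccc1)C(=[N+]=[N-])C2=O | intermediate
17 | ring-contracted ketene, 5-methoxy-8-(oxomethylidene)-7-phenyl-1-(2-phenylethyl)-2-oxabicyclo[4.2.0]oct-4-en-3-one (centres carried over from 16) | COC1=CC(=O)O[C@]2(CCc3ccccc3)[C@H]1[C@H](c1ccccc1)C2=C=O | intermediate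
18 | (1R,6S,7S)-5-methoxy-3-oxo-7-phenyl-1-(2-phenylethyl)-2-oxabicyclo[4.2.0]oct-4-ene-8-carboxylic acid (C8 epimer mixture) | COC1=CC(=O)O[C@]2(CCc3ccccc3)[C@H]1[C@H](c1ccccc1)C2C(=O)O | intermediate
19 | methyl acetoacetate | COC(=O)CC(C)=O | starting material
20 | N-acylimidazole of 18 (C8 epimer mixture) | COC1=CC(=O)O[C@]2(CCc3ccccc3)[C@H]1[C@H](c1ccccc1)C2C(=O)n1ccnc1 | intermediate
21 | sodium lithium dianion of methyl acetoacetate | [Na+].[Li+].[CH2-]C(=O)[CH-]C(=O)OC | intermediate
22 | methyl 5-[(1R,6S,7S)-5-methoxy-3-oxo-7-phenyl-1-(2-phenylethyl)-2-oxabicyclo[4.2.0]oct-4-en-8-yl]-3,5-dioxopentanoate (C8 epimer mixture) | COC1=CC(=O)O[C@]2(CCc3ccccc3)[C@H]1[C@H](c1ccccc1)C2C(=O)CC(=O)CC(=O)OC | intermediate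
23 | (1R,6S,7S,8S)-8-(4-hydroxy-2-oxo-2H-pyran-6-yl)-5-methoxy-7-phenyl-1-(2-phenylethyl)-2-oxabicyclo[4.2.0]oct-4-en-3-one | COC1=CC(=O)O[C@]2(CCc3ccccc3)[C@H]1[C@H](c1ccccc1)[C@H]2c1cc(O)cc(=O)o1 | intermediate
24 | (1R,6S,7S,8S)-5-methoxy-8-(4-methoxy-2-oxo-2H-pyran-6-yl)-7-phenyl-1-(2-phenylethyl)-2-oxabicyclo[4.2.0]oct-4-en-3-one | COC1=CC(=O)O[C@]2(CCc3ccccc3)[C@H]1[C@H](c1ccccc1)[C@H]2c1cc(OC)cc(=O)o1 | target

Total step count: 12. Longest linear sequence: 12 steps (1 to 24).

Steps most likely to fail

Step 2. The carbene may divert cinnamaldehyde into homoenolate or redox pathways before the Michael step, and closure onto the ketone may discriminate poorly between its two faces, which would weaken the chirality relay to C7a.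

Step 9. Loss of N2 may outrun migration, so that a free carbene undergoes 1,2-hydride shift from C5 or O–H insertion with water, and prolonged irradiation may degrade the product. The fallback sets out from 14 and replaces the carbene route by an anionic ring contraction. Bromination at C6 with phenyltrimethylammonium tribromide in THF gives (4aS,5R,7aR)-6-bromo-4-methoxy-5-phenyl-7a-(2-phenylethyl)-4a,5,6,7a-tetrahydrocyclopenta[b]pyran-2,7-dione F1. Because C7a carries no hydrogen, LiOH in aqueous THF at 0 °C can only trigger the quasi-Favorskii (semibenzilic) shift of C7a onto C6 with loss of bromide. Acidification, which also recloses any opened ring A lactone, returns to 18.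

Step 11. Lactonisation may outpace enolisation toward C8 and leave the side chain cis to phenyl, or the C8 enolate may expel the ring A carboxylate from C1 (β-elimination with opening of ring A). The fallback sets out from 18 and fixes C8 on a simple ketone before the pyranone is built. Coupling with N,O-dimethylhydroxylamine (EDC, HOBt) gives (1R,6S,7S)-N,5-dimethoxy-N-methyl-3-oxo-7-phenyl-1-(2-phenylethyl)-2-oxabicyclo[4.2.0]oct-4-ene-8-carboxamide F2. MeMgBr in THF at −40 °C gives the acetylcyclobutane, whose only enolisable methine is C8; catalytic DBU in CH2Cl2 equilibrates it to (1R,6S,7S,8R)-8-acetyl-5-methoxy-7-phenyl-1-(2-phenylethyl)-2-oxabicyclo[4.2.0]oct-4-en-3-one F3 (acetyl trans to phenyl), the classical epimerisation of acylcyclobutanes. Kinetic silylation (LiHMDS, TMSCl, THF, −78 °C) gives (1R,6S,7S,8R)-5-methoxy-7-phenyl-1-(2-phenylethyl)-8-[1-(trimethylsilyloxy)ethenyl]-2-oxabicyclo[4.2.0]oct-4-en-3-one F4. Condensation with malonyl dichloride (Et2O, −78 °C to rt) builds the 4-hydroxy-2-pyranone directly and rejoins the route at 23.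

Further compounds
F1 | step 9 | (4aS,5R,7aR)-6-bromo-4-methoxy-5-phenyl-7a-(2-phenylethyl)-4a,5,6,7a-tetrahydrocyclopenta[b]pyran-2,7-dione (C6 epimers) | COC1=CC(=O)O[C@]2(CCc3ccccc3)[C@H]1[C@H](c1ccccc1)C(Br)C2=O
F2 | step 11 | (1R,6S,7S)-N,5-dimethoxy-N-methyl-3-oxo-7-phenyl-1-(2-phenylethyl)-2-oxabicyclo[4.2.0]oct-4-ene-8-carboxamide (C8 epimer mixture) | COC1=CC(=O)O[C@]2(CCc3ccccc3)[C@H]1[C@H](c1ccccc1)C2C(=O)N(C)OC
F3 | step 11 | (1R,6S,7S,8R)-8-acetyl-5-methoxy-7-phenyl-1-(2-phenylethyl)-2-oxabicyclo[4.2.0]oct-4-en-3-one | COC1=CC(=O)O[C@]2(CCc3ccccc3)[C@H]1[C@H](c1ccccc1)[C@H]2C(C)=O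
F4 | step 11 | (1R,6S,7S,8R)-5-methoxy-7-phenyl-1-(2-phenylethyl)-8-[1-(trimethylsilyloxy)ethenyl]-2-oxabicyclo[4.2.0]oct-4-en-3-one | COC1=CC(=O)O[C@]2(CCc3ccccc3)[C@H]1[C@H](c1ccccc1)[C@H]2C(=C)O[Si](C)(C)C
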